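**Retrosynthetic overview**

- The strategy rests on ring B (C1'–C6', with the ether oxygen on C1', pentyl on C2', hydroxyls on C4' and C6'). It is a folded 5-aryloxyundecane-2,4,6-trione, carried as its cyclic dehydrated form, a 3-aryloxy-6-methyl-2-pentyl-4-pyranone. Hydroxide opens the pyranone and an aldol reaction (bond C2'–C3') closes ring B last.
- The pyranone comes from a 3-methylisoxazole (masked 1,3-diketone) by N–O hydrogenolysis and acid closure. The future diaryl ether oxygen is attached earlier by SN2 of the ring A phenol on an α-bromo ketone, so no C(sp2)–O coupling and no phenol protection is needed.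
- The bromo ketone comes from 3,5-dimethylisoxazole and methyl hexanoate (lateral lithiation, acylation, bromination).
- The ring A phenol comes from 3,5-dimethoxybenzaldehyde: bromination, butyl Grignard addition, Br–Li exchange/CO2 to a phthalide, permanganate oxidation to the keto acid, esterification, chelation-controlled O-demethylation.
- Ring order: ring A is bought as a benzene; the pyranone ring is formed in step 10; ring B in step 11.

Key step: step 11

Remark: the target has no stereocentre; the sp3 centres of 3–7, 15, 16 and 20 are racemic or transient and each is destroyed later. The 2-acylbenzoic acids 8 and 21 are drawn as open keto acids, which may equilibrate with their 3-hydroxyphthalide (lactol) tautomers.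

**Route**

Step 1
Reactants: 1 3,5-dimethoxybenzaldehyde
Product: 2 2-bromo-3,5-dimethoxybenzaldehyde
Conditions: NBS (1.05 equiv), MeCN, 0 °C to rt
Reagents that add atoms: N-bromosuccinimide, O=C1CCC(=O)N1Br
Why: Electrophilic aromatic bromination should go to C2, which is para to one methoxy group and ortho to the other, rather than to the more crowded C4 between the two methoxy groups.

Step 2
Reactants: 2 2-bromo-3,5-dimethoxybenzaldehyde
Product: 3 1-(2-bromo-3,5-dimethoxyphenyl)pentan-1-ol (racemic)
Conditions: n-BuMgBr (1.2 equiv), THF, −78 to 0 °C; 1 M HCl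
Reagents that add atoms: n-butylmagnesium bromide, CCCC[Mg]Br
Why: Grignard 1,2-addition to the aldehyde, with the aryl bromide inert at this temperature; the new carbinol centre is racemic and is oxidised away in step 4.

Step 3
Reactants: 3 1-(2-bromo-3,5-dimethoxyphenyl)pentan-1-ol
Product: 6 3-butyl-5,7-dimethoxy-2-benzofuran-1(3H)-one (racemic), via dilithio species 4 (not isolated), via hydroxy acid 5 (not isolated)
Conditions: n-BuLi (2.2 equiv), THF, −78 °C; CO2 (g), −78 °C to rt; 2 M HCl, rt
Reagents that add atoms: carbon dioxide, O=C=O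
Why: Deprotonation of the alcohol and bromine–lithium exchange give the aryllithium at the carbon between the carbinol and a methoxy group, which is carboxylated, and the γ-hydroxy acid lactonises on acidification (halogen–metal exchange/carboxylation route to phthalides).

Step 4
Reactants: 6 3-butyl-5,7-dimethoxy-2-benzofuran-1(3H)-one
Product: 8 2,4-dimethoxy-6-pentanoylbenzoic acid, via sodium hydroxy carboxylate 7 (not isolated)
Conditions: NaOH (2 M aq), 80 °C; then KMnO4 (0.7 equiv, aq), 0 °C to rt; filter; HCl to pH 2
Reagents that add atoms: sodium hydroxide, [Na+].[OH-]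
Why: Hydroxide opens the lactone to the γ-hydroxy carboxylate, which cannot relactonise in base, and cold alkaline permanganate oxidises the secondary benzylic alcohol to the aryl ketone (classical phthalide to 2-acylbenzoic acid oxidation), the aryl methyl ethers and alkyl chain being inert at this temperature.

Step 5
Reactants: 8 2,4-dimethoxy-6-pentanoylbenzoic acid
Product: 9 methyl 2,4-dimethoxy-6-pentanoylbenzoate
Conditions: MeI (1.5 equiv), K2CO3, DMF, rt
Reagents that add atoms: iodomethane, CI
Why: SN2 alkylation of the carboxylate should give the open (normal) methyl ester and not the pseudo ester that acid-catalysed esterification of a 2-acylbenzoic acid would give.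

Step 6
Reactants: 9 methyl 2,4-dimethoxy-6-pentanoylbenzoate
Product: 10 methyl 2-hydroxy-4-methoxy-6-pentanoylbenzoate
Conditions: BCl3 (1.2 equiv, 1 M in CH2Cl2), CH2Cl2, −78 to 0 °C; H2O
Reagents that add atoms: none
Why: BCl3 bound to the ester carbonyl cleaves only the ortho methyl ether through a six-membered chelate, whereas the C4 methoxy group cannot chelate and is kept (chelation-controlled selective O-demethylation).

Step 7
Reactants: 11 3,5-dimethylisoxazole, 12 methyl hexanoate
Product: 14 1-(3-methyl-1,2-oxazol-5-yl)heptan-2-one, via lithiomethyl isoxazole 13 (not isolated)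
Conditions: 11 (2.2 equiv), n-BuLi (2.1 equiv), THF, −78 °C; then 12 (1.0 equiv), −78 to 0 °C; 1 M HCl
Reagents that add atoms: none
Why: Lateral lithiation occurs at the kinetically more acidic C5 methyl group and the carbanion is acylated by the ester (Claisen-type acylation), the product being stored as its enolate by the second equivalent of carbanion so that it is not attacked again.

Step 8
Reactants: 14 1-(3-methyl-1,2-oxazol-5-yl)heptan-2-one
Product: 15 1-bromo-1-(3-methyl-1,2-oxazol-5-yl)heptan-2-one (racemic)
Conditions: NBS (1.0 equiv), p-TsOH·H2O (10 mol%), CH2Cl2, 0 °C to rt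
Reagents that add atoms: N-bromosuccinimide, O=C1CCC(=O)N1Br
Why: Acid-catalysed α-bromination through the enol conjugated with the isoxazole, which forms far more readily at the doubly activated methylene than at C3 of the chain.

Step 9
Reactants: 10 methyl 2-hydroxy-4-methoxy-6-pentanoylbenzoate, 15 1-bromo-1-(3-methyl-1,2-oxazol-5-yl)heptan-2-one
Product: 16 methyl 4-methoxy-2-{[1-(3-methyl-1,2-oxazol-5-yl)-2-oxoheptyl]oxy}-6-pentanoylbenzoate (racemic)
Conditions: K2CO3 (1.5 equiv), acetone, rt
Reagents that add atoms: none
Why: Williamson ether synthesis, the phenoxide displacing bromide by SN2 at an sp3 carbon activated by both the adjacent ketone and the heteroaryl ring; the isoxazole has no acidic or electrophilic site under these conditions.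

Step 10
Reactants: 16 methyl 4-methoxy-2-{[1-(3-methyl-1,2-oxazol-5-yl)-2-oxoheptyl]oxy}-6-pentanoylbenzoate
Product: 18 methyl 4-methoxy-2-[(6-methyl-4-oxo-2-pentyl-4H-pyran-3-yl)oxy]-6-pentanoylbenzoate, via enaminone 17 (not isolated)
Conditions: H2 (1 atm), Raney Ni (W-2, washed neutral), EtOH, rt; filter; then 2 M HCl, THF, rt to 40 °C
Reagents that add atoms: none
Why: Hydrogenolysis of the weak N–O bond unmasks the (Z)-β-amino enone, and in acid the enol oxygen of the hexanoyl ketone adds to the protonated vinylogous amide carbon (6-exo-trig) with loss of ammonium to give the 4-pyranone (isoxazole as masked 1,3-diketone), acid being applied at once because the free amine would otherwise close onto the ketone to a 4-pyridone.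

Step 11
Reactants: 18 methyl 4-methoxy-2-[(6-methyl-4-oxo-2-pentyl-4H-pyran-3-yl)oxy]-6-pentanoylbenzoate
Product: 21 2-(2,4-dihydroxy-6-pentylphenoxy)-4-methoxy-6-pentanoylbenzoic acid, via triketone acid 19 (not isolated), via aldol adduct 20 (not isolated)
Conditions: KOH (2 M aq, 8 equiv), 1,4-dioxane, degassed, argon, rt 1 h then 60 °C; 2 M HCl to pH 2, 0 °C
Reagents that add atoms: potassium hydroxide, [K+].[OH-]
Why: Proposed new method: hydroxide adds to C2 or C6 of the vinylogous ester of 18 and opens the ring to the enolate of triketone 19, while the methyl ester is cleaved early with help from the ortho ketone (its hydroxide adduct lactonises onto the ester and the pseudo acid reopens to the keto carboxylate), so that no ester remains for a Dieckmann closure. The dienolate reaching the terminal methyl carbon then attacks the hexanoyl ketone in a 6-(enolendo)-exo-trig aldol reaction that forms the C2'–C3' bond and ring B as aldol 20, and loss of water followed by enolisation to the aromatic ring makes the sequence irreversible. The closest known reaction is the hydroxide-mediated conversion of 2,6-dialkyl-4-pyranones and the corresponding 2,4,6-triketones into 5-alkylresorcinols (2,6-dimethyl-4-pyranone to orcinol); a 3-aryloxy group on the pyranone has not been carried through it. No stereocentre remains, since the carbinol and ether carbons of 20 both become sp2. The selectivity needed is methyl-onto-hexanoyl aldol over hexanoyl-α-methylene-onto-acetyl aldol and over retro-Claisen cleavage: the primary carbanion is less hindered and forms without engaging the tetrasubstituted aryloxy enolate, the hexanoyl carbonyl is made more electrophilic by the adjacent aryloxy oxygen, and degassed hydroxide of moderate strength and temperature keeps the chain as a polyanion that resists hydroxide addition.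

**Compound list**

1 | 3,5-dimethoxybenzaldehyde | COc1cc(C=O)cc(OC)c1 | starting material
2 | 2-bromo-3,5-dimethoxybenzaldehyde | COc1cc(C=O)c(Br)c(OC)c1 | intermediate
3 | 1-(2-bromo-3,5-dimethoxyphenyl)pentan-1-ol (racemic) | CCCCC(O)c1cc(OC)cc(OC)c1Br | intermediate
4 | lithium 1-(2-lithio-3,5-dimethoxyphenyl)pentan-1-olate (racemic) | CCCCC(O[Li])c1cc(OC)cc(OC)c1[Li] | intermediate
5 | 2-(1-hydroxypentyl)-4,6-dimethoxybenzoic acid (racemic) | CCCCC(O)c1cc(OC)cc(OC)c1C(=O)O | intermediate
6 | 3-butyl-5,7-dimethoxy-2-benzofuran-1(3H)-one (racemic) | CCCCC1OC(=O)c2c(OC)cc(OC)cc21 | intermediate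
7 | sodium 2-(1-hydroxypentyl)-4,6-dimethoxybenzoate (racemic) | CCCCC(O)c1cc(OC)cc(OC)c1C(=O)[O-].[Na+] | intermediate
8 | 2,4-dimethoxy-6-pentanoylbenzoic acid | CCCCC(=O)c1cc(OC)cc(OC)c1C(=O)O | intermediate
9 | methyl 2,4-dimethoxy-6-pentanoylbenzoate | CCCCC(=O)c1cc(OC)cc(OC)c1C(=O)OC | intermediate
10 | methyl 2-hydroxy-4-methoxy-6-pentanoylbenzoate | CCCCC(=O)c1cc(OC)cc(O)c1C(=O)OC | intermediate
11 | 3,5-dimethylisoxazole | Cc1cc(C)on1 | starting material
12 | methyl hexanoate | CCCCCC(=O)OC | starting material
13 | [(3-methyl-1,2-oxazol-5-yl)methyl]lithium | [Li]Cc1cc(C)no1 | intermediate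
14 | 1-(3-methyl-1,2-oxazol-5-yl)heptan-2-one | CCCCCC(=O)Cc1cc(C)no1 | intermediate
15 | 1-bromo-1-(3-methyl-1,2-oxazol-5-yl)heptan-2-one (racemic) | CCCCCC(=O)C(Br)c1cc(C)no1 | intermediate
16 | methyl 4-methoxy-2-{[1-(3-methyl-1,2-oxazol-5-yl)-2-oxoheptyl]oxy}-6-pentanoylbenzoate (racemic) | CCCCCC(=O)C(Oc1cc(OC)cc(C(=O)CCCC)c1C(=O)OC)c1cc(C)no1 | intermediate
17 | methyl 2-{[(2Z)-2-amino-4,6-dioxoundec-2-en-5-yl]oxy}-4-methoxy-6-pentanoylbenzoate (racemic) | C/C(N)=C/C(=O)C(Oc1cc(OC)cc(C(=O)CCCC)c1C(=O)OC)C(=O)CCCCC | intermediate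
18 | methyl 4-methoxy-2-[(6-methyl-4-oxo-2-pentyl-4H-pyran-3-yl)oxy]-6-pentanoylbenzoate | CCCCCc1oc(C)cc(=O)c1Oc1cc(OC)cc(C(=O)CCCC)c1C(=O)OC | intermediate
19 | 4-methoxy-6-pentanoyl-2-[(2,4,6-trioxoundecan-5-yl)oxy]benzoic acid (racemic, present as its polyanion) | CCCCCC(=O)C(Oc1cc(OC)cc(C(=O)CCCC)c1C(=O)O)C(=O)CC(C)=O | intermediate
20 | 2-[(2-hydroxy-4,6-dioxo-2-pentylcyclohexyl)oxy]-4-methoxy-6-pentanoylbenzoic acid (configuration undefined, transient) | CCCCCC1(O)CC(=O)CC(=O)C1Oc1cc(OC)cc(C(=O)CCCC)c1C(=O)O | intermediate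
21 | 2-(2,4-dihydroxy-6-pentylphenoxy)-4-methoxy-6-pentanoylbenzoic acid (CNP0189595.0) | CCCCCc1cc(O)cc(O)c1Oc1cc(OC)cc(C(=O)CCCC)c1C(=O)O | target

**Step count**

Total steps: 11. Longest linear sequence: 9 steps (steps 1–6, 9, 10, 11, from 3,5-dimethoxybenzaldehyde).

**Steps most likely to fail**

Step 11 (bears the label "Proposed new method:"). The aldol closure may take the other course, the hexanoyl α-methylene attacking the acetyl carbonyl. Retro-Claisen fragmentation of the aryloxy-substituted triketone may also outrun cyclisation, and the resorcinolate may be oxidised by air. The fallback uses known chemistry and runs from 10 to 21. Ring B is taken from olivetol (5-pentylbenzene-1,3-diol, CCCCCc1cc(O)cc(O)c1) and the ether is made by metal-free O-arylation with a diaryliodonium salt. Olivetol is benzylated (BnBr, K2CO3, DMF) to 1,3-bis(benzyloxy)-5-pentylbenzene F1. Iodination para to one benzyloxy group (NIS, MeCN) gives 1,5-bis(benzyloxy)-2-iodo-3-pentylbenzene F2. Oxidation and ligand exchange (mCPBA, TsOH·H2O, MeCN; then 1,3,5-trimethoxybenzene) give [2,4-bis(benzyloxy)-6-pentylphenyl](2,4,6-trimethoxyphenyl)iodonium tosylate F3. Phenol 10 is arylated with F3 (K2CO3, MeCN, 50 °C; the trimethoxyphenyl group is the ligand that is not transferred) to methyl 2-[2,4-bis(benzyloxy)-6-pentylphenoxy]-4-methoxy-6-pentanoylbenzoate F4. Hydrogenolysis (H2, Pd/C, EtOAc, rt) gives methyl 2-(2,4-dihydroxy-6-pentylphenoxy)-4-methoxy-6-pentanoylbenzoate F5, and LiOH (THF/H2O, rt) then gives 21.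

Step 10. The freed amino group may close onto the hexanoyl ketone to a 4-pyridone before acid intervenes, or hydrogenolysis may go on to cleave the activated C–OAr bond. The fallback avoids nitrogen and runs from 10 to 18. (E)-4-Methoxypent-3-en-2-one (CC(=O)/C=C(\C)OC) is deprotonated at the acetyl methyl group (LiN(SiMe3)2, 2 equiv, THF, −78 °C) and acylated with hexanoyl chloride to (E)-2-methoxyundec-2-ene-4,6-dione F6. Chlorination between the two carbonyl groups (NCS, CH2Cl2, rt) gives (E)-5-chloro-2-methoxyundec-2-ene-4,6-dione F7. Phenol 10 displaces the chloride (K2CO3, acetone, rt, as 3-chloropentane-2,4-dione does with phenols) to give methyl 4-methoxy-2-{[(2E)-2-methoxy-4,6-dioxoundec-2-en-5-yl]oxy}-6-pentanoylbenzoate F8. TFA (CH2Cl2, rt) closes the pyranone with loss of methanol to 18.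

Step 9. The hindered, hydrogen-bonded phenoxide may displace too slowly at the secondary, enolisable bromide. Enolisation of 15, bromine transfer to the electron-rich phenol, or Dieckmann-type attack of the product carbanion on the ortho ester could then take over. The fallback runs from 14 and 10 to 16. Regitz diazo transfer to 14 (4-acetamidobenzenesulfonyl azide, DBU, MeCN, 0 °C) gives 1-diazo-1-(3-methyl-1,2-oxazol-5-yl)heptan-2-one F9. Rh2(OAc)4 (1 mol%, CH2Cl2, rt) then inserts the carbene into the O–H bond of 10 under neutral conditions to give 16.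

**Further compounds**

F1 | step 11 | 1,3-bis(benzyloxy)-5-pentylbenzene | CCCCCc1cc(OCc2ccccc2)cc(OCc2ccccc2)c1
F2 | step 11 | 1,5-bis(benzyloxy)-2-iodo-3-pentylbenzene | CCCCCc1cc(OCc2ccccc2)cc(OCc2ccccc2)c1I
F3 | step 11 | [2,4-bis(benzyloxy)-6-pentylphenyl](2,4,6-trimethoxyphenyl)iodonium 4-methylbenzenesulfonate | CCCCCc1cc(OCc2ccccc2)cc(OCc2ccccc2)c1[I+]c1c(OC)cc(OC)cc1OC.Cc1ccc(S(=O)(=O)[O-])cc1
F4 | step 11 | methyl 2-[2,4-bis(benzyloxy)-6-pentylphenoxy]-4-methoxy-6-pentanoylbenzoate | CCCCCc1cc(OCc2ccccc2)cc(OCc2ccccc2)c1Oc1cc(OC)cc(C(=O)CCCC)c1C(=O)OC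
F5 | step 11 | methyl 2-(2,4-dihydroxy-6-pentylphenoxy)-4-methoxy-6-pentanoylbenzoate | CCCCCc1cc(O)cc(O)c1Oc1cc(OC)cc(C(=O)CCCC)c1C(=O)OC
F6 | step 10 | (E)-2-methoxyundec-2-ene-4,6-dione | CCCCCC(=O)CC(=O)/C=C(\C)OC
F7 | step 10 | (E)-5-chloro-2-methoxyundec-2-ene-4,6-dione (racemic) | CCCCCC(=O)C(Cl)C(=O)/C=C(\C)OC
F8 | step 10 | methyl 4-methoxy-2-{[(2E)-2-methoxy-4,6-dioxoundec-2-en-5-yl]oxy}-6-pentanoylbenzoate (racemic) | CCCCCC(=O)C(Oc1cc(OC)cc(C(=O)CCCC)c1C(=O)OC)C(=O)/C=C(\C)OC
F9 | step 9 | 1-diazo-1-(3-methyl-1,2-oxazol-5-yl)heptan-2-one | CCCCCC(=O)C(=[N+]=[N-])c1cc(C)no1
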